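The earlier runs and the new flask are simulated with constants of no real substance; scatter was added.

The partner is the limiting reagent here, with less of it charged, 16.0 mM, than the 20 mM of either substrate, and the steps on offer take it two ways: by the making of either product and by the quench with protic impurity.

- dawn: left-handed substrate 20 mM; right-handed substrate 20 mM; partner 16 mM; protic impurity 5 mM; free catalyst 100 µM; run made earlier
- flask: left-handed substrate 20 mM; partner 16.0 mM; protic impurity 10.0 mM; free catalyst 100 µM; right-handed substrate 20 mM

- dawn (time / h: left-handed product / %, left-handed substrate / %): 0.200: 1.9, 48.6; 0.333: 0, 49.6; 0.417: 3.0, 47.2; 0.667: 4.2, 46.5; 1.00: 5.5, 45.8; 1.50: 6.4, 44.3; 2.50: 9.9, 39.6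

(scatter of a reading: 1 percentage point)

- apparent order in partner when 10 % of the left-handed substrate and right-handed substrate together are converted (percent change of the rate of making left-handed product for one percent more partner charged)
- factor on the rate of making left-handed product when 10 % of the left-handed substrate and right-handed substrate together are converted if free catalyst is charged twice over

- free catalyst is single-handed; left-handed substrate and right-handed substrate are mirror images of each other, charged as a racemate, each of them at the stated concentration
- steps thought possible: partner + protic impurity -> quenched reagent; partner + free catalyst + right-handed substrate -> free catalyst + right-handed product; free catalyst -> spent catalyst; partner + free catalyst + left-handed substrate -> free catalyst + left-handed product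
- no earlier run changes the charge of free catalyst; that part of a forecast is a guess
- no earlier run changes the charge of protic impurity; that part of a forecast is a guess
- no earlier run changes the charge of partner; that part of a forecast is a guess

The mirror-image pair gives me a zero for the scale: each turnover uses one partner whichever hand reacts, so the mark at 10 % takes 4.00 mM of partner at any selectivity. At that mark the substrates are fixed, so the rate follows c(partner) there. So the apparent order is the partner leverage: c(partner) charged over c(partner) standing at the mark, as long as the amount quenched does not shift with the charge. With no quench it is 1.33, and with instant quench of the flask's 10.0 mM impurity it is 8.00. But the dawn slope, 2.20 mM h⁻¹ over the first 1.00 h and then 1.17 mM h⁻¹, carries too much scatter to time the quench. So my own reckoning takes the geometric middle, 3.26. For the doubled catalyst I start from a factor of 2, plus what partner an earlier mark saves.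

The forecast gives 6.5 (3 to 11) and 2.2 (1.9 to 3.2), on the case “If impurity quenching is fast”, so its order stands higher than my 3.26.

The flask gives an order of 1.6 and a factor of 2.21.

    partner + protic impurity → quenched reagent (k = 0.128 L mol⁻¹ min⁻¹)
    partner + free catalyst + right-handed substrate → free catalyst + right-handed product (k = 57.1 L² mol⁻² min⁻¹)
    free catalyst → spent catalyst (k = 9.16 × 10⁻⁶ min⁻¹)
    partner + free catalyst + left-handed substrate → free catalyst + left-handed product (k = 1110 L² mol⁻² min⁻¹)

Up to the mark at 2.51 h the making of left-handed product and the quench ran side by side, the making using partner 1.7 times as fast as the quench at the start, and on the leverage the order 1.6 means 9.83 mM of partner stood at the mark, the quench having taken 2.17 mM, which lies between the quenched reagent of 0.865 mM at 0.800 h and 2.90 mM at 4.00 h. With free catalyst charged twice over, the mark comes near 1.25 h, the quench takes about 1.08 mM, and the same count gives a factor of 2.22, where the simulation gives 2.21.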